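A direct plan would C-prenylate 2,4,6-trihydroxybenzaldehyde A1 to the mono-prenyl aldehyde A2 and would join two molecules of A2 by acid-catalysed condensation with a branched C8 aldehyde to the bridged dialdehyde A3.
Both formyl groups of A3 would then be turned into (2R)-2-methylbut-3-enoyl groups by an enantioselective rhodium-catalysed hydroacylation of buta-1,3-diene A4 to give the bis(2-methylbut-3-enoyl) compound A5, and the two vinyl groups would be reduced with diimide.
Weakest would be the twofold hydroacylation: it would set both stereocentres by an untested catalyst-controlled addition on the most advanced intermediate. Linear addition, attack on the prenyl alkenes and conjugation of the new double bond would all be open, and an (R,S) by-product differing only at two remote centres would hardly be separable.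
Second would be the diimide reduction: with the hydroacylation it would spend two late steps on making a five-carbon acyl group that a simple chiral acid could deliver complete, with any over-reduction paid for in final material.
Third would be the sulfonic acid-catalysed bridging, preceded by a statistical mono-prenylation: ortho-prenyl phenols would be exposed to chroman formation and the trihydroxybenzaldehyde to ipso attack with loss of the formyl group.

Plan of the new route
Retrosynthesis: in each benzene ring the bond between the acyl-bearing carbon and the neighbouring C–OH carbon that flanks the bridge is cut (Claisen disconnection). This unfolds each ring into a 3,5,7-trioxo ester chain and, by lactonisation, into a 4-hydroxy-2-pyranone; the two bridge C–C bonds are then cut at pyranone C3 to give two identical pyranones and 6-methylheptanal.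
Enabling feature: in both rings the six carbons alternate C–OH and C–substituent, and the acyl C=O continues this 1,3-pattern outside the ring, so each ring with its ketone is a folded tetraketide (oxygen at chain C1, C3, C5, C7). The two rings are identical and share one sp3 carbon, which is C1 of an aldehyde.
Ring order: the two pyranone rings are made first, the bridge joins them, and both benzene rings arise last and together by isomerisation of the bis-pyranone.
The weak steps do not arise: both (R) centres come in with (R)-2-methylbutanoic acid, no formyl group is elaborated, prenyl enters by C-alkylation of acetylacetone, no phloroglucinol is substituted selectively, and no acid meets an ortho-prenyl phenol before the final work-up.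

Key step: step 6

Remark: (2R)-2-methylbutanoic acid and 6-methylheptanal are taken as commercial; the acid supplies both stereocentres, each of which is (R) in the target.

Step 1
Reactants: 1 pentane-2,4-dione (acetylacetone); 2 1-bromo-3-methylbut-2-ene (prenyl bromide)
Product: 3 3-(3-methylbut-2-en-1-yl)pentane-2,4-dione
Conditions: 1 (2.0 equiv), 2 (1.0 equiv), K2CO3 (1.1 equiv), acetone, 56 °C
Reagents that add atoms: none
Why: C-alkylation of the potassium enolate of a 1,3-diketone with an allylic bromide, in which the doubly activated central carbon reacts and the excess of inexpensive 1 limits dialkylation; the substituted carbon bears two identical acetyl groups and is not a stereocentre.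

Step 2
Reactants: 3 3-(3-methylbut-2-en-1-yl)pentane-2,4-dione
Product: 5 4-hydroxy-6-methyl-5-(3-methylbut-2-en-1-yl)-2H-pyran-2-one, via diketo acid 4 (not isolated)
Conditions: LiN(iPr)2 (2.2 equiv), THF, −78 to 0 °C; CO2 (gas, excess), −78 °C; cold 1 M HCl to pH 2, extraction; crude 4 with 1,1'-carbonyldiimidazole (1.2 equiv), THF (0.02 M), 0 °C to rt
Reagents that add atoms: carbon dioxide, O=C=O
Why: Carboxylation of a 1,3-diketone dianion followed by dehydrative lactonisation: the second deprotonation occurs at a terminal methyl group because the central carbon is already an enolate, carbon dioxide is taken up at that most basic carbon, and the acyl imidazole of 4 is closed by the enol oxygen of the far ketone (6-exo-trig) to the 4-hydroxy-2-pyranone without any strong acid that could attack the prenyl group.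

Step 3
Reactants: 6 (2R)-2-methylbutanoic acid
Product: 8 (2R)-N-methoxy-N,2-dimethylbutanamide, via acyl imidazole 7 (not isolated)
Conditions: 1,1'-carbonyldiimidazole (1.1 equiv), CH2Cl2, 0 °C to rt; then MeNH(OMe)·HCl (1.2 equiv), rt
Reagents that add atoms: N,O-dimethylhydroxylamine hydrochloride, CNOC.Cl
Why: Weinreb amide formation through an acyl imidazole, an activation that does not pass through a ketene, so the alpha stereocentre of 6 should be carried into 8 unchanged.

Step 4
Reactants: 5 4-hydroxy-6-methyl-5-(3-methylbut-2-en-1-yl)-2H-pyran-2-one; 8 (2R)-N-methoxy-N,2-dimethylbutanamide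
Product: 9 4-hydroxy-6-[(3R)-3-methyl-2-oxopentyl]-5-(3-methylbut-2-en-1-yl)-2H-pyran-2-one
Conditions: 5 (1.0 equiv), LiN(iPr)2 (2.1 equiv), THF/DMPU, −78 °C; 8 (1.1 equiv), −78 to −20 °C; poured into cold 1 M HCl (pH 3)
Reagents that add atoms: none
Why: Acylation of the dianion of a 4-hydroxy-6-methyl-2-pyranone at the 6-methyl carbon (the last-formed and most nucleophilic site) with a Weinreb amide, whose lithium-chelated tetrahedral adduct survives until the acidic quench, so that no ketone with an alpha stereocentre is exposed to the base and the (R) centre is retained.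

Step 5
Reactants: 9 4-hydroxy-6-[(3R)-3-methyl-2-oxopentyl]-5-(3-methylbut-2-en-1-yl)-2H-pyran-2-one (2.0 equiv); 10 6-methylheptanal (1.0 equiv)
Product: 12 3,3'-(6-methylheptane-1,1-diyl)bis[4-hydroxy-6-[(3R)-3-methyl-2-oxopentyl]-5-(3-methylbut-2-en-1-yl)-2H-pyran-2-one], via alkylidene pyrandione 11 (not isolated)
Conditions: NaOAc (10 mol%), EtOH, 40 °C, Ar
Reagents that add atoms: none
Why: Knoevenagel condensation followed by Michael addition (the dicoumarol-type 2:1 reaction of 4-hydroxy-2-pyranones with aldehydes), in which the vinylogous acid 9 reacts at C3, its only nucleophilic ring carbon and far more readily ionised than the side-chain methylene, alkylidene dione 11 is captured by a second molecule of 9, and the bridge carbon receives two identical groups so that no stereocentre arises while the weak buffer leaves the ketone alpha centres and the prenyl groups untouched.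

Step 6
Reactants: 12 3,3'-(6-methylheptane-1,1-diyl)bis[4-hydroxy-6-[(3R)-3-methyl-2-oxopentyl]-5-(3-methylbut-2-en-1-yl)-2H-pyran-2-one]
Product: 15 (2R,2'R)-1,1'-[(6-methylheptane-1,1-diyl)bis[2,4,6-trihydroxy-5-(3-methylbut-2-en-1-yl)benzene-3,1-diyl]]bis(2-methylbutan-1-one) (the target CNP0245910.1), via ring-opened bis(trioxo ester) 13 (not isolated), via half-cyclised arene trioxo ester 14 (not isolated)
Conditions: Mg(OMe)2 (8 equiv), MeOH, 65 °C, Ar; then 0.5 M HCl to pH 4 at 0 °C, EtOAc
Reagents that add atoms: none
Why: Proposed new method: magnesium-bound methoxide should add to each lactone carbonyl and open the anionic pyranone to the magnesium chelate of a 3,5,7-trioxo ester (13; chain numbered from the ester carbon C1), whose C6 methylene, flanked by the C5 and C7 carbonyls, attacks C1 in a Claisen (Dieckmann-type) condensation, and loss of methoxide with enolisation of the resulting 2-acylcyclohexane-1,3,5-trione gives the aromatic 2,4,6-trihydroxyphenyl ketone, first on one half (14) and then on the other. The closest known reaction type is the Mg(OMe)2-mediated isomerisation of 6-(2-oxoalkyl)-4-hydroxy-2-pyranones lacking substituents at C3 and C5 into acylphloroglucinols, together with the Mg(OMe)2 methanolysis of 4-hydroxy-6-methyl-2-pyranone to methyl 3,5-dioxohexanoate; a twofold version on a C3-bridged, fully substituted pyranone that ends in hexasubstituted rings is the new element. Each benzene ring closes by 6-exo-trig attack of an enolate carbon on an ester carbonyl, forming the C6–C1 bond, that is the ring bond between the acyl-bearing carbon and the C–OH carbon next to the bridge. No stereocentre is formed: the bridge carbon carries two identical groups before and after, and the two (R) centres should survive because their carbonyl is enolised toward the far more acidic C6 throughout and ends as an aryl ketone conjugated to ortho and para phenoxides, which methoxide does not deprotonate at the alpha carbon. The step needs Claisen over aldol closure, and the substrate secures it: the orsellinate-type aldol (C2 onto the C7 ketone) would make C2 quaternary because C2 bears the bridge, so that adduct cannot aromatise and stays reversible, while the Claisen product leaves the equilibrium as a magnesium phenoxide. Fragmentation and recombination at the bridge under base would be degenerate because both rings are identical.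

**Compound list**

1 | pentane-2,4-dione (acetylacetone) | CC(=O)CC(C)=O | starting material
2 | 1-bromo-3-methylbut-2-ene (prenyl bromide) | CC(C)=CCBr | starting material
3 | 3-(3-methylbut-2-en-1-yl)pentane-2,4-dione | CC(=O)C(CC=C(C)C)C(C)=O | intermediate
4 | 4-(3-methylbut-2-en-1-yl)-3,5-dioxohexanoic acid (C4 labile, unspecified) | CC(=O)C(CC=C(C)C)C(=O)CC(=O)O | intermediate (not isolated)
5 | 4-hydroxy-6-methyl-5-(3-methylbut-2-en-1-yl)-2H-pyran-2-one | CC1=C(CC=C(C)C)C(O)=CC(=O)O1 | intermediate
6 | (2R)-2-methylbutanoic acid | CC[C@@H](C)C(=O)O | starting material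
7 | (2R)-1-(1H-imidazol-1-yl)-2-methylbutan-1-one | CC[C@@H](C)C(=O)n1ccnc1 | intermediate (not isolated)
8 | (2R)-N-methoxy-N,2-dimethylbutanamide | CC[C@@H](C)C(=O)N(C)OC | intermediate
9 | 4-hydroxy-6-[(3R)-3-methyl-2-oxopentyl]-5-(3-methylbut-2-en-1-yl)-2H-pyran-2-one | CC[C@@H](C)C(=O)CC1=C(CC=C(C)C)C(O)=CC(=O)O1 | intermediate
10 | 6-methylheptanal | CC(C)CCCCC=O | starting material
11 | 3-(6-methylheptylidene)-6-[(3R)-3-methyl-2-oxopentyl]-5-(3-methylbut-2-en-1-yl)-2H-pyran-2,4(3H)-dione (alkene geometry unspecified) | CC[C@@H](C)C(=O)CC1=C(CC=C(C)C)C(=O)C(=CCCCCC(C)C)C(=O)O1 | intermediate (not isolated)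
12 | 3,3'-(6-methylheptane-1,1-diyl)bis[4-hydroxy-6-[(3R)-3-methyl-2-oxopentyl]-5-(3-methylbut-2-en-1-yl)-2H-pyran-2-one] (bridge carbon not stereogenic) | CC[C@@H](C)C(=O)CC1=C(CC=C(C)C)C(O)=C(C(CCCCC(C)C)C2=C(O)C(CC=C(C)C)=C(CC(=O)[C@H](C)CC)OC2=O)C(=O)O1 | intermediate (key-step precursor)
13 | dimethyl 2,2'-(6-methylheptane-1,1-diyl)bis[(8R)-8-methyl-4-(3-methylbut-2-en-1-yl)-3,5,7-trioxodecanoate] (magnesium chelate in the flask; enolisable chain carbons unspecified) | CC[C@@H](C)C(=O)CC(=O)C(CC=C(C)C)C(=O)C(C(=O)OC)C(CCCCC(C)C)C(C(=O)OC)C(=O)C(CC=C(C)C)C(=O)CC(=O)[C@H](C)CC | intermediate (not isolated)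
14 | methyl (8R)-8-methyl-2-{6-methyl-1-[2,4,6-trihydroxy-3-[(2R)-2-methylbutanoyl]-5-(3-methylbut-2-en-1-yl)phenyl]heptyl}-4-(3-methylbut-2-en-1-yl)-3,5,7-trioxodecanoate (bridge and enolisable chain carbons unspecified; all forms converge on 15) | CC[C@@H](C)C(=O)c1c(O)c(CC=C(C)C)c(O)c(C(CCCCC(C)C)C(C(=O)OC)C(=O)C(CC=C(C)C)C(=O)CC(=O)[C@H](C)CC)c1O | intermediate (not isolated)
15 | (2R,2'R)-1,1'-[(6-methylheptane-1,1-diyl)bis[2,4,6-trihydroxy-5-(3-methylbut-2-en-1-yl)benzene-3,1-diyl]]bis(2-methylbutan-1-one) | CC[C@@H](C)C(=O)c1c(O)c(CC=C(C)C)c(O)c(C(CCCCC(C)C)c2c(O)c(CC=C(C)C)c(O)c(C(=O)[C@H](C)CC)c2O)c1O | target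

Total step count: 6. Longest linear sequence: 5 steps (steps 1, 2, 4, 5, 6); step 3 is a one-step side branch.

Steps most likely to fail

Step 6 (Proposed new method). Methoxide may fail to open the hindered, doubly anionic, C3-branched lactones, or the opened chains may be lost through cross-chain aldol closure or retro-Michael cleavage at the bridge before the Claisen closure occurs. The fallback sets out from 9 and returns at 15. The ring transformation would be run on the monomer, where C3 is unsubstituted as in the known cases and magnesium chelation alone has to favour Claisen over aldol closure. Treatment of 9 with Mg(OMe)2 in refluxing methanol should give the acylphloroglucinol (2R)-2-methyl-1-[2,4,6-trihydroxy-3-(3-methylbut-2-en-1-yl)phenyl]butan-1-one F1. Two molecules of F1 would then be joined at their only free ring carbon with 10 (0.5 equiv) under buffered amine catalysis (pyrrolidinium acetate, CH2Cl2/MeOH, rt) in a Knoevenagel–Michael sequence to give 15, so the bridge is formed last and without strong acid.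

Step 4. The sparingly soluble pyranone dianion may form incompletely or react sluggishly with the alpha-branched amide, and surplus amide base may cleave the N–O bond of 8. The fallback sets out from 3 and 8 and returns at 9. The chain would be acylated before the pyranone exists. The dianion of 3 (LiN(iPr)2, 2.1 equiv, THF, 0 °C) with 8 should give the triketone (7R)-7-methyl-3-(3-methylbut-2-en-1-yl)nonane-2,4,6-trione F2. Its trianion (LiN(iPr)2, 3.1 equiv, deprotonation at the terminal methyl group) would be carboxylated with CO2 to (8R)-8-methyl-4-(3-methylbut-2-en-1-yl)-3,5,7-trioxodecanoic acid F3, and lactonisation of F3 with 1,1'-carbonyldiimidazole would give 9.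

Step 5. The aldehyde may condense at the activated side-chain methylene in competition with C3, and the bis-adduct may cyclodehydrate to a fused pyranopyran. The fallback sets out from 5 and 10 and returns at 12. The bridge would be made before the keto side chains exist. Condensation of 5 (2 equiv) with 10 under the same buffered conditions should give 3,3'-(6-methylheptane-1,1-diyl)bis[4-hydroxy-6-methyl-5-(3-methylbut-2-en-1-yl)-2H-pyran-2-one] F4. Its tetra-anion (LiN(iPr)2, 4.2 equiv, THF/DMPU, −78 °C) would be acylated at both 6-methyl groups with 8 (2.2 equiv) to give 12.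

Further compounds
F1 | step 6 | (2R)-2-methyl-1-[2,4,6-trihydroxy-3-(3-methylbut-2-en-1-yl)phenyl]butan-1-one | CC[C@@H](C)C(=O)c1c(O)cc(O)c(CC=C(C)C)c1O
F2 | step 4 | (7R)-7-methyl-3-(3-methylbut-2-en-1-yl)nonane-2,4,6-trione | CC[C@@H](C)C(=O)CC(=O)C(CC=C(C)C)C(C)=O
F3 | step 4 | (8R)-8-methyl-4-(3-methylbut-2-en-1-yl)-3,5,7-trioxodecanoic acid | CC[C@@H](C)C(=O)CC(=O)C(CC=C(C)C)C(=O)CC(=O)O
F4 | step 5 | 3,3'-(6-methylheptane-1,1-diyl)bis[4-hydroxy-6-methyl-5-(3-methylbut-2-en-1-yl)-2H-pyran-2-one] | CC1=C(CC=C(C)C)C(O)=C(C(CCCCC(C)C)C2=C(O)C(CC=C(C)C)=C(C)OC2=O)C(=O)O1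
A1 | direct plan | 2,4,6-trihydroxybenzaldehyde | O=Cc1c(O)cc(O)cc1O
A2 | direct plan | 2,4,6-trihydroxy-3-(3-methylbut-2-en-1-yl)benzaldehyde | O=Cc1c(O)c(CC=C(C)C)c(O)cc1O
A3 | direct plan | 5,5'-(6-methylheptane-1,1-diyl)bis[2,4,6-trihydroxy-3-(3-methylbut-2-en-1-yl)benzaldehyde] | O=Cc1c(O)c(CC=C(C)C)c(O)c(C(CCCCC(C)C)c2c(O)c(CC=C(C)C)c(O)c(C=O)c2O)c1O
A4 | direct plan | buta-1,3-diene | C=CC=C
A5 | direct plan | (2R,2'R)-1,1'-[(6-methylheptane-1,1-diyl)bis[2,4,6-trihydroxy-5-(3-methylbut-2-en-1-yl)benzene-3,1-diyl]]bis(2-methylbut-3-en-1-one) | C=C[C@@H](C)C(=O)c1c(O)c(CC=C(C)C)c(O)c(C(CCCCC(C)C)c2c(O)c(CC=C(C)C)c(O)c(C(=O)[C@H](C)C=C)c2O)c1O
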